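**Retrosynthetic overview**

1. Agrimol F (24) comes from its hepta-O-benzyl ether 23 by hydrogenolysis of all seven benzyl ethers.
2. 23 is cut at both aryl–CH2 bonds of ring B (B3–CH2 and B5–CH2), giving the bromo-iodo core 6, the ring A benzylzinc chloride 16 and the ring C benzylzinc chloride 21; these are joined in one flask, iodide first, bromide second.
3. Structural basis: ring B carries its butyryl group at B1 and is mirror-symmetric through the B1···B4 axis, so the bridge-bearing carbons B3 and B5 are equivalent and either arm (acetyl ring A, butyryl ring C) may occupy either halogen site.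
4. Core 6 comes from butyrylphloroglucinol by benzylation, bromination and iodination; both arms come from one aldehyde 10 (2,4,6-trihydroxytoluene, formylation, para-O-methylation), then C-acylation, benzylation, reduction, chlorination and zinc insertion.
5. No ring is constructed: rings A, B and C are all carried in from phloroglucinol-type starting materials and are joined in the order B + A, then C.

Key step: step 17

Assumption: agrimol F has no stereocentre and is treated as the fully aromatic hexaphenol; ring A is the acetyl-bearing terminal ring, ring B the central butyryl ring, ring C the butyryl-bearing terminal ring.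

**Route**

Step 1
Reactants: 1 phloroglucinol; 2 butyryl chloride
Product: 3 1-(2,4,6-trihydroxyphenyl)butan-1-one
Conditions: AlCl3 (3.5 equiv), CH2Cl2–MeNO2, 0 °C to 40 °C; aq. HCl work-up
Reagents that add atoms: none
Why: Friedel–Crafts C-acylation of the highly nucleophilic triphenol, where the first acyl group, chelated to aluminium, deactivates the ring so that monoacylation should dominate with one equivalent of acid chloride.

Step 2
Reactants: 3 1-(2,4,6-trihydroxyphenyl)butan-1-one
Product: 4 1-[2,4,6-tris(benzyloxy)phenyl]butan-1-one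
Conditions: BnBr (3.6 equiv), K2CO3 (4.5 equiv), DMF, 70 °C
Reagents that add atoms: benzyl bromide, BrCc1ccccc1
Why: Williamson etherification, in which the dipolar aprotic medium favours O- over C-benzylation and heating with excess halide should also alkylate the two chelated ortho hydroxyls.

Step 3
Reactants: 4 1-[2,4,6-tris(benzyloxy)phenyl]butan-1-one
Product: 5 1-[2,4,6-tris(benzyloxy)-3-bromophenyl]butan-1-one
Conditions: N-bromosuccinimide (1.0 equiv), MeCN, 0 °C, dark
Reagents that add atoms: N-bromosuccinimide, O=C1CCC(=O)N1Br
Why: Electrophilic aromatic bromination at one of two equivalent ring positions flanked by benzyloxy groups; the bromine installed deactivates and crowds the ring, so one equivalent should stop at the monobromide more cleanly than halogenation of the free triphenol would.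

Step 4
Reactants: 5 1-[2,4,6-tris(benzyloxy)-3-bromophenyl]butan-1-one
Product: 6 1-[2,4,6-tris(benzyloxy)-3-bromo-5-iodophenyl]butan-1-one
Conditions: N-iodosuccinimide (1.3 equiv), CF3CO2H (0.2 equiv), MeCN, rt
Reagents that add atoms: N-iodosuccinimide, O=C1CCC(=O)N1I
Why: Acid-activated electrophilic iodination at the only remaining ring C–H, which is still activated by two ortho and one para alkoxy group; iodine is introduced after bromine so that no ipso exchange of halogens can occur.

Step 5
Reactants: 7 2,4,6-trihydroxytoluene
Product: 9 2,4,6-trihydroxy-3-methylbenzaldehyde, via iminium chloride 8 (not isolated)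
Conditions: POCl3 (1.1 equiv), DMF, EtOAc, 0 °C to rt; then H2O, 60 °C
Reagents that add atoms: N,N-dimethylformamide, CN(C)C=O; water, O
Why: Vilsmeier–Haack formylation at one of the two equivalent free positions, where the aryl iminium salt should precipitate from ethyl acetate and so escape a second formylation before it is hydrolysed.

Step 6
Reactants: 9 2,4,6-trihydroxy-3-methylbenzaldehyde
Product: 10 2,6-dihydroxy-4-methoxy-3-methylbenzaldehyde
Conditions: Me2SO4 (1.0 equiv), K2CO3 (1.0 equiv), acetone, rt
Reagents that add atoms: dimethyl sulfate, COS(=O)(=O)OC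
Why: Williamson O-methylation under weak base, directed to the 4-hydroxyl because it is the only hydroxyl not hydrogen-bonded to the formyl group and, as a vinylogous carboxylic acid para to the aldehyde, the most acidic one.

Step 7
Reactants: 10 2,6-dihydroxy-4-methoxy-3-methylbenzaldehyde; 11 acetyl chloride
Product: 12 3-acetyl-2,6-dihydroxy-4-methoxy-5-methylbenzaldehyde
Conditions: TiCl4 (3 equiv), CH2Cl2, 0 °C to 40 °C; 1 M HCl work-up
Reagents that add atoms: none
Why: Friedel–Crafts acylation of a formylphloroglucinol at its single free ring position, which remains activated by three oxygen substituents; TiCl4 is chosen over AlCl3 to spare the methyl ether that ends up ortho to the new ketone.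

Step 8
Reactants: 12 3-acetyl-2,6-dihydroxy-4-methoxy-5-methylbenzaldehyde
Product: 13 3-acetyl-2,6-bis(benzyloxy)-4-methoxy-5-methylbenzaldehyde
Conditions: BnBr (2.6 equiv), K2CO3 (3 equiv), DMF, 60 °C
Reagents that add atoms: benzyl bromide, BrCc1ccccc1
Why: Williamson etherification of the two chelated phenols, which cannot be diverted to nuclear C-benzylation because the ring has no C–H left.

Step 9
Reactants: 13 3-acetyl-2,6-bis(benzyloxy)-4-methoxy-5-methylbenzaldehyde
Product: 14 1-[2,4-bis(benzyloxy)-3-(hydroxymethyl)-6-methoxy-5-methylphenyl]ethan-1-one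
Conditions: NaBH4 (0.35 equiv), THF–MeOH, −20 °C
Reagents that add atoms: none
Why: Chemoselective borohydride reduction, since an aldehyde is reduced far faster than the doubly ortho-substituted, twisted aryl methyl ketone at low temperature with a limited amount of hydride.

Step 10
Reactants: 14 1-[2,4-bis(benzyloxy)-3-(hydroxymethyl)-6-methoxy-5-methylphenyl]ethan-1-one
Product: 15 1-[2,4-bis(benzyloxy)-3-(chloromethyl)-6-methoxy-5-methylphenyl]ethan-1-one
Conditions: SOCl2 (1.2 equiv), CH2Cl2, 0 °C; evaporated and used crude
Reagents that add atoms: thionyl chloride, O=S(Cl)Cl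
Why: Chlorodehydroxylation of an electron-rich benzylic alcohol through its chlorosulfite; the fully substituted ring offers no site for Friedel–Crafts self-alkylation, so the chloride should survive until it is used.

Step 11
Reactants: 15 1-[2,4-bis(benzyloxy)-3-(chloromethyl)-6-methoxy-5-methylphenyl]ethan-1-one
Product: 16 {[3-acetyl-2,6-bis(benzyloxy)-4-methoxy-5-methylphenyl]methyl}zinc chloride (ring A benzylzinc chloride, THF solution)
Conditions: Zn dust (2 equiv, activated by BrCH2CH2Br and Me3SiCl), LiCl (1.5 equiv), THF, 25 °C; titrated with I2, used as solution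
Reagents that add atoms: zinc, [Zn]
Why: LiCl-mediated direct insertion of zinc into a benzylic C–Cl bond (Knochel-type zincation), giving a reagent too weakly nucleophilic to attack or enolise the aryl ketone.

Step 12
Reactants: 10 2,6-dihydroxy-4-methoxy-3-methylbenzaldehyde; 2 butyryl chloride
Product: 17 3-butanoyl-2,6-dihydroxy-4-methoxy-5-methylbenzaldehyde
Conditions: TiCl4 (3 equiv), CH2Cl2, 0 °C to 40 °C; 1 M HCl work-up
Reagents that add atoms: none
Why: Friedel–Crafts acylation at the only free ring position of the formylphloroglucinol monomethyl ether, on the same grounds as step 7.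

Step 13
Reactants: 17 3-butanoyl-2,6-dihydroxy-4-methoxy-5-methylbenzaldehyde
Product: 18 2,6-bis(benzyloxy)-3-butanoyl-4-methoxy-5-methylbenzaldehyde
Conditions: BnBr (2.6 equiv), K2CO3 (3 equiv), DMF, 60 °C
Reagents that add atoms: benzyl bromide, BrCc1ccccc1
Why: Williamson etherification of both chelated phenols on a ring with no free C–H, as in step 8.

Step 14
Reactants: 18 2,6-bis(benzyloxy)-3-butanoyl-4-methoxy-5-methylbenzaldehyde
Product: 19 1-[2,4-bis(benzyloxy)-3-(hydroxymethyl)-6-methoxy-5-methylphenyl]butan-1-one
Conditions: NaBH4 (0.35 equiv), THF–MeOH, −20 °C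
Reagents that add atoms: none
Why: Chemoselective borohydride reduction of the aldehyde in the presence of the hindered, twisted aryl propyl ketone.

Step 15
Reactants: 19 1-[2,4-bis(benzyloxy)-3-(hydroxymethyl)-6-methoxy-5-methylphenyl]butan-1-one
Product: 20 1-[2,4-bis(benzyloxy)-3-(chloromethyl)-6-methoxy-5-methylphenyl]butan-1-one
Conditions: SOCl2 (1.2 equiv), CH2Cl2, 0 °C; evaporated and used crude
Reagents that add atoms: thionyl chloride, O=S(Cl)Cl
Why: Chlorodehydroxylation of the benzylic alcohol through its chlorosulfite, as in step 10.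

Step 16
Reactants: 20 1-[2,4-bis(benzyloxy)-3-(chloromethyl)-6-methoxy-5-methylphenyl]butan-1-one
Product: 21 {[2,6-bis(benzyloxy)-3-butanoyl-4-methoxy-5-methylphenyl]methyl}zinc chloride (ring C benzylzinc chloride, THF solution)
Conditions: Zn dust (2 equiv, activated by BrCH2CH2Br and Me3SiCl), LiCl (1.5 equiv), THF, 25 °C; titrated with I2, used as solution
Reagents that add atoms: zinc, [Zn]
Why: LiCl-mediated direct zinc insertion into the benzylic C–Cl bond with tolerance of the ketone, as in step 11.

Step 17
Reactants: 6 1-[2,4,6-tris(benzyloxy)-3-bromo-5-iodophenyl]butan-1-one; 16 ring A benzylzinc chloride; 21 ring C benzylzinc chloride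
Product: 23 hepta-O-benzyl agrimol F, via monocoupled aryl bromide 22 (not isolated)
Conditions: Pd(OAc)2 (3 mol %), SPhos (6 mol %), THF; 16 (1.05 equiv) added slowly at 25 °C until 6 is consumed; then 21 (1.4 equiv), 60 °C
Reagents that add atoms: none
Why: Pd(OAc)2 is reduced in the flask by a trace of the zinc reagent to zerovalent palladium, which with SPhos adds oxidatively to the C–I bond of 6 at ambient temperature, transmetalates with 16 and eliminates reductively to give bromide 22; once 21 is added and the mixture warmed, the same cycle runs at the C–Br bond. The closest known reaction type is the halogen-selective sequential Negishi coupling of benzylzinc halides with a bromoiodoarene. No ring is closed and no stereocentre is formed; the step makes the two C(sp2)–C(sp3) bonds B3–CH2 and B5–CH2. The selectivity required is one arm per halogen, and it should be secured by the much faster oxidative addition into C–I than into the equally crowded C–Br bond, by metering 16 to about one equivalent and by holding the temperature down until the iodide is gone; because B3 and B5 are mirror-related, it is immaterial which arm enters at which halogen. The benzylzinc chlorides carry no β-hydrogen and leave the three aryl ketones alone, and the CH2 unit holds the two doubly ortho-substituted rings apart at the metal, which the bulky biaryl phosphine is built to accommodate. Since neither formaldehyde nor acid or base is present, retro-Friedel–Crafts exchange of the methylene bridges, the usual difficulty of phloroglucinol oligomer synthesis, has no pathway.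

Step 18
Reactants: 23 hepta-O-benzyl agrimol F
Product: 24 agrimol F
Conditions: H2 (1 atm), Pd/C (10 wt%), EtOAc–MeOH, rt
Reagents that add atoms: none
Why: Catalytic hydrogenolysis of the seven benzyl aryl ethers under neutral conditions, which should leave the strongly chelated, vinylogous-acid aryl ketones and the diarylmethane bridges untouched at ambient pressure and temperature.

**Compound list**

1 | phloroglucinol | Oc1cc(O)cc(O)c1 | starting material
2 | butyryl chloride | CCCC(Cl)=O | starting material
3 | 1-(2,4,6-trihydroxyphenyl)butan-1-one | CCCC(=O)c1c(O)cc(O)cc1O | intermediate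
4 | 1-[2,4,6-tris(benzyloxy)phenyl]butan-1-one | CCCC(=O)c1c(OCc2ccccc2)cc(OCc2ccccc2)cc1OCc1ccccc1 | intermediate
5 | 1-[2,4,6-tris(benzyloxy)-3-bromophenyl]butan-1-one | CCCC(=O)c1c(OCc2ccccc2)c(Br)c(OCc2ccccc2)cc1OCc1ccccc1 | intermediate
6 | 1-[2,4,6-tris(benzyloxy)-3-bromo-5-iodophenyl]butan-1-one | CCCC(=O)c1c(OCc2ccccc2)c(Br)c(OCc2ccccc2)c(I)c1OCc1ccccc1 | intermediate
7 | 2,4,6-trihydroxytoluene | Cc1c(O)cc(O)cc1O | starting material
8 | N-[(2,4,6-trihydroxy-3-methylphenyl)methylidene]-N-methylmethanaminium chloride | Cc1c(O)cc(O)c(C=[N+](C)C)c1O.[Cl-] | intermediate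
9 | 2,4,6-trihydroxy-3-methylbenzaldehyde | Cc1c(O)cc(O)c(C=O)c1O | intermediate
10 | 2,6-dihydroxy-4-methoxy-3-methylbenzaldehyde | COc1cc(O)c(C=O)c(O)c1C | intermediate
11 | acetyl chloride | CC(Cl)=O | starting material
12 | 3-acetyl-2,6-dihydroxy-4-methoxy-5-methylbenzaldehyde | COc1c(C)c(O)c(C=O)c(O)c1C(C)=O | intermediate
13 | 3-acetyl-2,6-bis(benzyloxy)-4-methoxy-5-methylbenzaldehyde | COc1c(C)c(OCc2ccccc2)c(C=O)c(OCc2ccccc2)c1C(C)=O | intermediate
14 | 1-[2,4-bis(benzyloxy)-3-(hydroxymethyl)-6-methoxy-5-methylphenyl]ethan-1-one | COc1c(C)c(OCc2ccccc2)c(CO)c(OCc2ccccc2)c1C(C)=O | intermediate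
15 | 1-[2,4-bis(benzyloxy)-3-(chloromethyl)-6-methoxy-5-methylphenyl]ethan-1-one | COc1c(C)c(OCc2ccccc2)c(CCl)c(OCc2ccccc2)c1C(C)=O | intermediate
16 | {[3-acetyl-2,6-bis(benzyloxy)-4-methoxy-5-methylphenyl]methyl}zinc chloride (ring A benzylzinc chloride) | CC(=O)c1c(OCc2ccccc2)c(C[Zn]Cl)c(OCc2ccccc2)c(C)c1OC | intermediate
17 | 3-butanoyl-2,6-dihydroxy-4-methoxy-5-methylbenzaldehyde | CCCC(=O)c1c(OC)c(C)c(O)c(C=O)c1O | intermediate
18 | 2,6-bis(benzyloxy)-3-butanoyl-4-methoxy-5-methylbenzaldehyde | CCCC(=O)c1c(OC)c(C)c(OCc2ccccc2)c(C=O)c1OCc1ccccc1 | intermediate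
19 | 1-[2,4-bis(benzyloxy)-3-(hydroxymethyl)-6-methoxy-5-methylphenyl]butan-1-one | CCCC(=O)c1c(OC)c(C)c(OCc2ccccc2)c(CO)c1OCc1ccccc1 | intermediate
20 | 1-[2,4-bis(benzyloxy)-3-(chloromethyl)-6-methoxy-5-methylphenyl]butan-1-one | CCCC(=O)c1c(OC)c(C)c(OCc2ccccc2)c(CCl)c1OCc1ccccc1 | intermediate
21 | {[2,6-bis(benzyloxy)-3-butanoyl-4-methoxy-5-methylphenyl]methyl}zinc chloride (ring C benzylzinc chloride) | CCCC(=O)c1c(OCc2ccccc2)c(C[Zn]Cl)c(OCc2ccccc2)c(C)c1OC | intermediate
22 | 1-[3-{[3-acetyl-2,6-bis(benzyloxy)-4-methoxy-5-methylphenyl]methyl}-2,4,6-tris(benzyloxy)-5-bromophenyl]butan-1-one | CCCC(=O)c1c(OCc2ccccc2)c(Br)c(OCc2ccccc2)c(Cc2c(OCc3ccccc3)c(C)c(OC)c(C(C)=O)c2OCc2ccccc2)c1OCc1ccccc1 | intermediate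
23 | hepta-O-benzyl agrimol F | CCCC(=O)c1c(OCc2ccccc2)c(Cc2c(OCc3ccccc3)c(C)c(OC)c(C(C)=O)c2OCc2ccccc2)c(OCc2ccccc2)c(Cc2c(OCc3ccccc3)c(C)c(OC)c(C(=O)CCC)c2OCc2ccccc2)c1OCc1ccccc1 | intermediate
24 | agrimol F | CCCC(=O)c1c(O)c(Cc2c(O)c(C)c(OC)c(C(C)=O)c2O)c(O)c(Cc2c(O)c(C)c(OC)c(C(=O)CCC)c2O)c1O | target

**Totals**

Total step count: 18.
Longest linear sequence: 9 steps (steps 5, 6, 7, 8, 9, 10, 11, 17, 18, from 2,4,6-trihydroxytoluene; the ring C arm is equally long through steps 12–16).

**Steps most likely to fail**

Step 17. The discrimination between the two halogens may break down: oxidative addition at C–Br could begin before the first arm is used up, which would scramble the two arms. The second, more crowded coupling may also stall, leaving protodehalogenation and benzyl homocoupling to take over. The fallback takes the selectivity from the order of halogenation instead. Setting out from monobromide 5, a single Negishi coupling with 16 (Pd(OAc)2, SPhos, THF, 60 °C) would give 1-[3-{[3-acetyl-2,6-bis(benzyloxy)-4-methoxy-5-methylphenyl]methyl}-2,4,6-tris(benzyloxy)phenyl]butan-1-one F1. Bromination of its one remaining ring B C–H with N-bromosuccinimide in MeCN would then give 22, where the route is rejoined; 22 is isolated and coupled with 21 as a separate run of the second half of step 17.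

Step 7 (step 12 carries the same risk). The Lewis acid may cleave the methyl ether once it sits ortho to the new ketone, or the formyl-deactivated ring may acylate too slowly. The fallback introduces the acetyl group by cross-coupling after the phenols are protected. Setting out from 10, benzylation (BnBr, K2CO3, DMF) would give 2,6-bis(benzyloxy)-4-methoxy-3-methylbenzaldehyde F2. Bromination of the single free ring position (N-bromosuccinimide, MeCN) would give 2,6-bis(benzyloxy)-3-bromo-4-methoxy-5-methylbenzaldehyde F3. Stille coupling with tributyl(1-ethoxyvinyl)stannane (Pd(PPh3)4, toluene, 100 °C) would give 2,6-bis(benzyloxy)-3-(1-ethoxyethenyl)-4-methoxy-5-methylbenzaldehyde F4, and hydrolysis of the enol ether (1 M HCl, THF, rt) would deliver 13, where the route is rejoined.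

Step 11 (step 16 carries the same risk). Wurtz-type homocoupling of the electron-rich benzylic chloride on the zinc surface, or slow insertion at the doubly ortho-flanked benzylic carbon, may leave a reagent of low titre. The fallback replaces the organozinc by a bench-stable boron nucleophile. Setting out from chloride 15, palladium-catalysed borylation (B2pin2, KOAc, Pd(dba)2 with tris(4-methoxyphenyl)phosphine, toluene, 50 °C) would give 1-[2,4-bis(benzyloxy)-6-methoxy-5-methyl-3-[(4,4,5,5-tetramethyl-1,3,2-dioxaborolan-2-yl)methyl]phenyl]ethan-1-one F5. Suzuki–Miyaura coupling of F5 with 6 at the C–I bond (PdCl2(dppf), Cs2CO3, THF–H2O, 60 °C) would give 22, where the route is rejoined; 22 is then coupled with 21 as in the second half of step 17.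

**Further compounds**

F1 | step 17 | 1-[3-{[3-acetyl-2,6-bis(benzyloxy)-4-methoxy-5-methylphenyl]methyl}-2,4,6-tris(benzyloxy)phenyl]butan-1-one | CCCC(=O)c1c(OCc2ccccc2)c(Cc2c(OCc3ccccc3)c(C)c(OC)c(C(C)=O)c2OCc2ccccc2)c(OCc2ccccc2)cc1OCc1ccccc1
F2 | step 7 | 2,6-bis(benzyloxy)-4-methoxy-3-methylbenzaldehyde | COc1cc(OCc2ccccc2)c(C=O)c(OCc2ccccc2)c1C
F3 | step 7 | 2,6-bis(benzyloxy)-3-bromo-4-methoxy-5-methylbenzaldehyde | COc1c(Br)c(OCc2ccccc2)c(C=O)c(OCc2ccccc2)c1C
F4 | step 7 | 2,6-bis(benzyloxy)-3-(1-ethoxyethenyl)-4-methoxy-5-methylbenzaldehyde | CCOC(=C)c1c(OC)c(C)c(OCc2ccccc2)c(C=O)c1OCc1ccccc1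
F5 | step 11 | 1-[2,4-bis(benzyloxy)-6-methoxy-5-methyl-3-[(4,4,5,5-tetramethyl-1,3,2-dioxaborolan-2-yl)methyl]phenyl]ethan-1-one | COc1c(C)c(OCc2ccccc2)c(CB2OC(C)(C)C(C)(C)O2)c(OCc2ccccc2)c1C(C)=O
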